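**Retrosynthetic overview** (clerodane numbering, see remark)
1. The target is a trans-decalin (ring A: C1–C5, C10; ring B: C5–C10) carrying the C18/C19 butenolide on C4/C5 and a furan-fused cycloheptanone (ring C: C1, C16, C13, C12, C11, C9, C10). The last disconnections are C2–OH (enone reduction), ring C at C12–C13 (Friedel–Crafts acylation of the furan) and the furan at C1–C16 (α'-arylation of a C2 enone).
2. The butenolide comes from an exocyclic C4=C18 methylene (singlet-oxygen ene reaction, then oxidative lactonisation with C19–OH); the C7 acetate comes from a C7 ketone.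
3. Key disconnection: rings B and A together, by a carbonylative radical cascade of an acyclic thionocarbonate: C8 radical + CO → C7 acyl radical → C6–C7 bond (ring B) → C5 radical → C4–C5 bond (ring A).
4. Enabling feature: C7 is an oxygen-bearing ring-B carbon flanked by the secondary C8 and by the methylene C6, whose other neighbour is the quaternary fusion atom C5 shared by ring A, ring B and the lactone. C7 can therefore enter as CO, C5=C6 as a 1,1-disubstituted alkene, and the radical left on C5 builds ring A.
5. The acyclic precursor comes from an enantioselective Ireland–Claisen rearrangement (C9–C10 bond, C9 quaternary). Ring order: B → A (same step) → lactone → furan attached → C.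

Key step: step 8

Remark: positions are cited by clerodane numbering (C7 carries the acetate, C5/C10 are the decalin fusion atoms, C18/C19 the lactone carbons, C12 the furyl ketone carbon, C16 the furan carbon bonded to C1); the (R,R)-bis-sulfonamide ligand of step 3 and the stannane of step 5 are taken as purchasable reagents.

**Step 1**
Reactants: 1 tert-butyl(but-3-yn-1-yloxy)dimethylsilane
Product: 3 (E)-5-(tert-butyldimethylsilyloxy)-3-methylpent-2-en-1-ol, via alkenylalane 2 (not isolated)
Conditions: AlMe3, Cp2ZrCl2 (cat.), CH2Cl2, 0 °C → rt; then n-BuLi, (CH2O)n, THF, −78 °C → rt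
Reagents that add atoms: trimethylaluminium C[Al](C)C; formaldehyde (as paraformaldehyde) C=O
Why: Zirconium-catalysed syn-carboalumination of the terminal alkyne (Negishi carboalumination) puts methyl on the internal carbon and aluminium on the terminal one, and the derived alanate adds to formaldehyde with retention, so only the (E)-trisubstituted allylic alcohol should form.

**Step 2**
Reactants: 3 (E)-5-(tert-butyldimethylsilyloxy)-3-methylpent-2-en-1-ol; 4 hept-6-ynoic acid
Product: 5 (E)-5-(tert-butyldimethylsilyloxy)-3-methylpent-2-en-1-yl hept-6-ynoate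
Conditions: DCC, DMAP (cat.), CH2Cl2, 0 °C → rt
Reagents that add atoms: none
Why: Steglich esterification of a primary allylic alcohol with an unhindered acid; no stereocentre is involved.

**Step 3**
Reactants: 5 allyl ester
Product: 7 (2R,3S)-3-[2-(tert-butyldimethylsilyloxy)ethyl]-3-methyl-2-(pent-4-yn-1-yl)pent-4-enoic acid, via boron ketene acetal 6 (not isolated)
Conditions: (R,R)-bis-sulfonamide, BBr3, CH2Cl2, rt, volatiles removed; then 5, i-Pr2NEt, CH2Cl2, −78 °C → −20 °C → rt; aqueous work-up
Reagents that add atoms: none
Why: Enantioselective Ireland–Claisen rearrangement of an achiral allyl ester through a chiral O-boron ketene acetal: soft enolisation under conditions chosen for the Z(O)-enolate, then a chair [3,3] shift in which the (E)-alkene places the silyloxyethyl arm equatorial and the pentynyl chain equatorial, which should set quaternary C9 and C10 in the relative sense of the target, while the C2-symmetric diazaborolidine selects the face (the antipodal controller is taken if the sense proves opposite).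

**Step 4**
Reactants: 7 pentenoic acid
Product: 9 (3R,4R)-4-[2-(tert-butyldimethylsilyloxy)ethyl]-4,5-dimethyl-3-(pent-4-yn-1-yl)oxolan-2-one (both C5 epimers of the lactone ring, i.e. C8), via hydroxy acid 8 (not isolated)
Conditions: Mn(dpm)3 [tris(dipivaloylmethanato)manganese, trivalent manganese] (cat.), PhSiH3, O2 (1 atm), i-PrOH/CH2Cl2, 0 °C → rt; then PPTS (cat.), CH2Cl2, rt
Reagents that add atoms: oxygen O=O
Why: Mukaiyama-type Markovnikov hydration by metal-hydride hydrogen-atom transfer to the monosubstituted alkene (a terminal alkyne is far less reactive in this mode), then closure of the γ-hydroxy acid to the five-membered lactone; the new C8 carbinol centre is not controlled and need not be, because it becomes a radical in step 8.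

**Step 5**
Reactants: 9 γ-lactone
Product: 10 4-[2-(tert-butyldimethylsilyloxy)ethyl]-5-hydroxy-1-(methoxymethoxy)-4-methyl-3-(pent-4-yn-1-yl)hexan-2-one (C3/C4 as C10/C9 of 7; C5 epimers; in equilibrium with its cyclic hemiketal)
Conditions: Bu3SnCH2OCH2OCH3, n-BuLi, THF, −78 °C; then 9, −78 °C; NH4Cl (aq)
Reagents that add atoms: (methoxymethoxy)methyllithium [Li]COCOC
Why: Addition of an α-alkoxymethyllithium (from tin–lithium exchange) to a γ-lactone stops at the lactolate at −78 °C, so exactly one C19 unit is introduced; excess reagent covers the acetylenic proton and no stereocentre is touched.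

**Step 6**
Reactants: 10 hydroxy ketone
Product: 11 4-[2-(tert-butyldimethylsilyloxy)ethyl]-2-[(methoxymethoxy)methyl]-4-methyl-3-(pent-4-yn-1-yl)hex-1-en-5-ol (C3/C4 as C10/C9 of 7; C5 epimers)
Conditions: Ph3PCH3Br, KHMDS, THF, 0 °C → rt
Reagents that add atoms: methylenetriphenylphosphorane C=P(c1ccccc1)(c1ccccc1)c1ccccc1
Why: Wittig methylenation of the keto form (opened from the hemiketal under the basic conditions) installs C6 as the free terminus of the 1,1-disubstituted alkene; C10, although α to the ketone, is shielded by the adjacent quaternary C9 and should not epimerise with the salt-free ylide.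

**Step 7**
Reactants: 11 alkenol
Product: 12 O-phenyl thionocarbonate of 11 (thionocarbonate on the C8 oxygen)
Conditions: PhOC(S)Cl, pyridine, DMAP (cat.), CH2Cl2, rt
Reagents that add atoms: O-phenyl chlorothionoformate S=C(Cl)Oc1ccccc1
Why: Acylation of the hindered secondary alcohol with a thionoformate gives the standard Barton–McCombie radical precursor.

**Step 8**
Reactants: 12 thionocarbonate
Product: 13 trans-decalin-7-one: 9-[2-(tert-butyldimethylsilyloxy)ethyl]-5-[(methoxymethoxy)methyl]-8,9-dimethyl-4-methylidene-decalin-7-one (C5, C8, C9, C10 as in the target)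
Conditions: CO (80 atm), Bu3SnH (slow addition), AIBN, benzene (0.01 M), 80 °C; then DBU (cat.), CH2Cl2, rt
Reagents that add atoms: carbon monoxide [C-]#[O+]
Why: The stannyl radical adds to the thiocarbonyl and β-scission releases the secondary C8 radical (Barton–McCombie fragmentation), which has only 4-exo or 5-endo cyclisation modes open and is therefore captured by CO (radical carbonylation) to give the acyl radical at C7. The acyl radical closes ring B by 6-endo-trig attack on C6, the unsubstituted terminus of the C5=C6 alkene (new C6–C7 bond); 5-exo attack at the fully substituted C5 is disfavoured and its product would ring-expand to the same tertiary C5 radical (Dowd–Beckwith pathway). The tertiary C5 radical then closes ring A by 6-exo-dig addition to the pendant alkyne (new C4–C5 bond, quaternary C5) and the vinyl radical takes hydrogen from Bu3SnH, leaving the exocyclic C4=C18 methylene. The closest known reaction types are carbonylative cyclisations of alkyl radicals under CO pressure and acyl-radical polyene cascades started from acyl selenides. C5 should be set through a chair–chair transition state in which the alkynyl tether on C10 is equatorial and the axial C9 methyl disfavours axial bond formation at C5, so the rings fuse trans with the CH2OMOM group axial; C8 forms unselectively and is then equilibrated with DBU to the equatorial-methyl epimer next to the new ketone. The step needs CO capture to beat direct reduction and 1,5-hydrogen transfer from the allylic C19–H (secured by 80 atm CO) and ring-A closure to beat reduction of the C5 radical (secured by keeping Bu3SnH at millimolar concentration), while reversible stannyl-radical addition to the alkyne is outrun by the irreversible thionocarbonate fragmentation.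

**Step 9**
Reactants: 13 decalin-7-one
Product: 14 the corresponding 7-ol with the hydroxyl axial, syn to the C5 and C9 angular substituents (C7 as in the target)
Conditions: LiBH(s-Bu)3 (L-Selectride), THF, −78 °C
Reagents that add atoms: none
Why: Hydride reduction with a bulky borohydride: the axial CH2OMOM on C5 and the axial methyl on C9 block the face syn to them, so hydride enters along the equatorial trajectory and the axial C7 alcohol of the target should result.

**Step 10**
Reactants: 14 axial alcohol
Product: 15 C7 acetate of 14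
Conditions: Ac2O, Et3N, DMAP, CH2Cl2, rt → 40 °C
Reagents that add atoms: acetic anhydride CC(=O)OC(C)=O
Why: DMAP-catalysed acetylation of the hindered axial alcohol installs the acetate of the target, which meets no strong base or strong hydride in the later steps.

**Step 11**
Reactants: 15 acetate with exocyclic methylene
Product: 17 allylic alcohol: C3=C4 alkene with CH2OH (C18) on C4, via allylic hydroperoxide 16 (not isolated)
Conditions: O2, hν, tetraphenylporphyrin (cat.), CH2Cl2, 0 °C; then PPh3
Reagents that add atoms: oxygen O=O
Why: Schenck ene reaction of singlet oxygen: only C3 carries allylic hydrogen (C5 is quaternary), so the double bond moves to C3=C4 and oxygen arrives on C18; PPh3 reduces the hydroperoxide.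

**Step 12**
Reactants: 17 allylic alcohol
Product: 18 triol (C18–OH, C19–OH, C12–OH; C7 acetate kept)
Conditions: HCl (cat.), MeOH, rt
Reagents that add atoms: none
Why: Acid-catalysed methanolysis removes the methoxymethyl acetal and the primary silyl ether in one operation, while the hindered secondary acetate should survive.

**Step 13**
Reactants: 18 triol
Product: 20 butenolide (C18 carbonyl, C19–O, C3=C4) with free C12 hydroxyl, via lactol 19 (not isolated)
Conditions: MnO2 (excess), CH2Cl2, rt
Reagents that add atoms: none
Why: MnO2 oxidises only the allylic C18 alcohol; the enal is trapped by the C19 hydroxyl as a five-membered lactol, which is oxidised on to the α-alkylidene butyrolactone, and the saturated C12 alcohol is left alone.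

**Step 14**
Reactants: 20 hydroxy butenolide
Product: 22 carboxylic acid at C12, via aldehyde 21 (not isolated)
Conditions: TEMPO (cat.), PhI(OAc)2, MeCN/H2O, rt
Reagents that add atoms: water O
Why: Oxoammonium oxidation of the primary alcohol in aqueous acetonitrile passes through the aldehyde hydrate to the acid without touching the lactone or the acetate.

**Step 15**
Reactants: 22 butenolide acid
Product: 23 C2 ketone (2-oxo-3-ene butenolide acid)
Conditions: Rh2(cap)4 [dirhodium tetrakis(caprolactamate)] (1 mol %), t-BuOOH (aq), ClCH2CH2Cl, 40 °C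
Reagents that add atoms: tert-butyl hydroperoxide CC(C)(C)OO
Why: Dirhodium-carboxamidate-catalysed allylic oxidation converts the only allylic methylene (C2; the other allylic position, C5, is quaternary) into the ketone, an enone-to-enedione type oxidation.

**Step 16**
Reactants: 23 enone acid; 24 2-bromofuran
Product: 26 C1-(furan-2-yl) enone acid, via silyl dienol ether silyl ester 25 (not isolated)
Conditions: TMSOTf, Et3N, CH2Cl2, 0 °C; then 24, Pd(dba)2, P(t-Bu)3, ZnF2, DMF, 80 °C; aqueous work-up
Reagents that add atoms: none
Why: Soft enolisation can go only toward C1 (C4 bears no hydrogen and the γ-carbon C5 is quaternary), giving the 2-silyloxy diene and, transiently, the silyl ester, which then undergoes palladium-catalysed α-arylation of a silyl enol ether with the heteroaryl bromide under fluoride activation; C1 stays epimerisable and is corrected in step 17.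

**Step 17**
Reactants: 26 furyl enone acid
Product: 28 tetracyclic 2,12-dione (ring C closed), via acid chloride 27 (not isolated)
Conditions: 1-chloro-N,N,2-trimethylprop-1-en-1-amine, CH2Cl2, 0 °C; then SnCl4, CH2Cl2 (high dilution), −78 → 0 °C
Reagents that add atoms: none
Why: The acid chloride, made under neutral conditions, acylates the furan intramolecularly at its 3-position (Friedel–Crafts acylation; the more reactive 5-position cannot be reached) to close seven-membered ring C; only the C1 epimer with the furyl group equatorial can cyclise and the Lewis acid equilibrates C1 through the enol, so the trans ring fusion with H1 anti to H10 should result.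

**Step 18**
Reactants: 28 tetracyclic dione
Product: 29 CNP0182929.1
Conditions: NaBH4, CeCl3·7H2O, MeOH, −78 °C
Reagents that add atoms: none
Why: Luche reduction: the activated C2 enone carbonyl should be reduced 1,2 in preference to the hindered, furan-conjugated C12 ketone, the lactone and the acetate, and axial hydride delivery from the face of H10 gives the pseudo-equatorial C2 alcohol trans to the C1–furan bond.

**Compound list**
1 | tert-butyl(but-3-yn-1-yloxy)dimethylsilane | C#CCCO[Si](C)(C)C(C)(C)C | starting material
2 | [(E)-4-(tert-butyldimethylsilyloxy)-2-methylbut-1-en-1-yl]dimethylalane | C[Al](C)/C=C(\C)CCO[Si](C)(C)C(C)(C)C | intermediate (not isolated)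
3 | (E)-5-(tert-butyldimethylsilyloxy)-3-methylpent-2-en-1-ol | OC/C=C(\C)CCO[Si](C)(C)C(C)(C)C | intermediate
4 | hept-6-ynoic acid | C#CCCCCC(=O)O | starting material
5 | (E)-5-(tert-butyldimethylsilyloxy)-3-methylpent-2-en-1-yl hept-6-ynoate | C#CCCCCC(=O)OC/C=C(\C)CCO[Si](C)(C)C(C)(C)C | intermediate
6 | Z(O)-boron ketene acetal of 5 carrying the (R,R)-4,5-diphenyl-1,3-bis[3,5-bis(trifluoromethyl)phenylsulfonyl]-1,3,2-diazaborolidin-2-yl group on oxygen | C#CCCC/C=C(\OB1N(S(=O)(=O)c2cc(cc(c2)C(F)(F)F)C(F)(F)F)[C@H](c2ccccc2)[C@@H](c2ccccc2)N1S(=O)(=O)c2cc(cc(c2)C(F)(F)F)C(F)(F)F)OC/C=C(\C)CCO[Si](C)(C)C(C)(C)C | intermediate (not isolated)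
7 | (2R,3S)-3-[2-(tert-butyldimethylsilyloxy)ethyl]-3-methyl-2-(pent-4-yn-1-yl)pent-4-enoic acid | OC(=O)[C@H](CCCC#C)[C@](C)(C=C)CCO[Si](C)(C)C(C)(C)C | intermediate
8 | 3-[2-(tert-butyldimethylsilyloxy)ethyl]-4-hydroxy-3-methyl-2-(pent-4-yn-1-yl)pentanoic acid (C2/C3 from 7, C4 epimers) | OC(=O)[C@H](CCCC#C)[C@](C)(C(C)O)CCO[Si](C)(C)C(C)(C)C | intermediate (not isolated)
9 | (3R,4R)-4-[2-(tert-butyldimethylsilyloxy)ethyl]-4,5-dimethyl-3-(pent-4-yn-1-yl)oxolan-2-one (C5 epimers) | CC1OC(=O)[C@H](CCCC#C)[C@@]1(C)CCO[Si](C)(C)C(C)(C)C | intermediate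
10 | 4-[2-(tert-butyldimethylsilyloxy)ethyl]-5-hydroxy-1-(methoxymethoxy)-4-methyl-3-(pent-4-yn-1-yl)hexan-2-one (open form of the hemiketal; C5 epimers) | COCOCC(=O)[C@H](CCCC#C)[C@](C)(C(C)O)CCO[Si](C)(C)C(C)(C)C | intermediate
11 | 4-[2-(tert-butyldimethylsilyloxy)ethyl]-2-[(methoxymethoxy)methyl]-4-methyl-3-(pent-4-yn-1-yl)hex-1-en-5-ol (C5 epimers) | COCOCC(=C)[C@H](CCCC#C)[C@](C)(C(C)O)CCO[Si](C)(C)C(C)(C)C | intermediate
12 | O-phenyl thionocarbonate of 11 | COCOCC(=C)[C@H](CCCC#C)[C@](C)(C(C)OC(=S)Oc1ccccc1)CCO[Si](C)(C)C(C)(C)C | intermediate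
13 | 9-[2-(tert-butyldimethylsilyloxy)ethyl]-5-[(methoxymethoxy)methyl]-8,9-dimethyl-4-methylidene-trans-decalin-7-one (clerodane locants) | O=C1C[C@@]2(COCOC)C(=C)CCC[C@@H]2[C@@](C)(CCO[Si](C)(C)C(C)(C)C)[C@@H]1C | intermediate
14 | axial 7-ol of 13 | O[C@@H]1C[C@@]2(COCOC)C(=C)CCC[C@@H]2[C@@](C)(CCO[Si](C)(C)C(C)(C)C)[C@@H]1C | intermediate
15 | 7-acetate of 14 | CC(=O)O[C@@H]1C[C@@]2(COCOC)C(=C)CCC[C@@H]2[C@@](C)(CCO[Si](C)(C)C(C)(C)C)[C@@H]1C | intermediate
16 | allylic hydroperoxide (C18–OOH, C3=C4) | CC(=O)O[C@@H]1C[C@@]2(COCOC)C(COO)=CCC[C@@H]2[C@@](C)(CCO[Si](C)(C)C(C)(C)C)[C@@H]1C | intermediate (not isolated)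
17 | allylic alcohol (C18–OH, C3=C4) | CC(=O)O[C@@H]1C[C@@]2(COCOC)C(CO)=CCC[C@@H]2[C@@](C)(CCO[Si](C)(C)C(C)(C)C)[C@@H]1C | intermediate
18 | 7-acetoxy-12,18,19-triol | CC(=O)O[C@@H]1C[C@@]2(CO)C(CO)=CCC[C@@H]2[C@@](C)(CCO)[C@@H]1C | intermediate
19 | C18 lactol (ring-closed form of the hydroxy enal) | CC(=O)O[C@@H]1C[C@@]23COC(O)C2=CCC[C@@H]3[C@@](C)(CCO)[C@@H]1C | intermediate (not isolated)
20 | 7-acetoxy-12-hydroxy-3-en-18,19-olide | CC(=O)O[C@@H]1C[C@@]23COC(=O)C2=CCC[C@@H]3[C@@](C)(CCO)[C@@H]1C | intermediate
21 | C12 aldehyde of 20 | CC(=O)O[C@@H]1C[C@@]23COC(=O)C2=CCC[C@@H]3[C@@](C)(CC=O)[C@@H]1C | intermediate (not isolated)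
22 | C12 carboxylic acid | CC(=O)O[C@@H]1C[C@@]23COC(=O)C2=CCC[C@@H]3[C@@](C)(CC(=O)O)[C@@H]1C | intermediate
23 | 2-oxo-3-en-18,19-olide C12 acid | CC(=O)O[C@@H]1C[C@@]23COC(=O)C2=CC(=O)C[C@@H]3[C@@](C)(CC(=O)O)[C@@H]1C | intermediate
24 | 2-bromofuran | Brc1ccco1 | starting material
25 | 2-(trimethylsilyloxy)-1,3-diene trimethylsilyl ester of 23 | CC(=O)O[C@@H]1C[C@@]23COC(=O)C2=CC(O[Si](C)(C)C)=C[C@@H]3[C@@](C)(CC(=O)O[Si](C)(C)C)[C@@H]1C | intermediate (not isolated)
26 | 1-(furan-2-yl)-2-oxo-3-en-18,19-olide C12 acid (furyl equatorial) | CC(=O)O[C@@H]1C[C@@]23COC(=O)C2=CC(=O)[C@@H](c4ccco4)[C@@H]3[C@@](C)(CC(=O)O)[C@@H]1C | intermediate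
27 | acid chloride of 26 | CC(=O)O[C@@H]1C[C@@]23COC(=O)C2=CC(=O)[C@@H](c4ccco4)[C@@H]3[C@@](C)(CC(=O)Cl)[C@@H]1C | intermediate (not isolated)
28 | 2-oxo analogue of the target (tetracyclic 2,12-dione) | CC(=O)O[C@@H]1C[C@@]23COC(=O)C2=CC(=O)[C@H]2c4occc4C(=O)C[C@@](C)([C@@H]1C)[C@@H]23 | intermediate
29 | CNP0182929.1 | CC(=O)O[C@@H]1C[C@@]23COC(=O)C2=C[C@H](O)[C@H]2c4occc4C(=O)C[C@@](C)([C@@H]1C)[C@@H]23 | target

**Step count and risks**
Total step count: 18. Longest linear sequence: 18 steps (from 1; 4 and 24 are purchased).

Three steps most likely to fail: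

1. Step 8. Possible failure processes: hydrogen transfer to the C8 radical before CO capture (from the tin hydride or by 1,5-shift from the allylic C19–H); reduction of the C5 radical before the alkyne closure; poor facial selectivity in the ring-A closure (cis fusion); incomplete equilibration at C8. Fallback (no C8 radical, no CO pressure; sets out from 11 and returns at 13): Dess–Martin oxidation of 11 should give the methyl ketone F1; methoxymethylenation with Ph3P=CHOMe the enol ether F2; mild hydrolysis (Hg(OAc)2, aqueous THF) the aldehyde F3; Pinnick oxidation the acid F4; (PhSe)2/PBu3 the Se-phenyl selenoester F5. F5 with Bu3SnH/AIBN in benzene at 80 °C under 1 atm CO would generate the C7 acyl radical directly and deliver 13 by the same two ring closures, followed by the DBU equilibration.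

2. Step 16. Possible failure processes: slow oxidative addition or decomposition of the bromofuran, protodesilylation of the dienol ether, or degradation of the enedione under the coupling conditions. Fallback (sets out from 23 and returns at 26): silyl dienol ether formation as in step 16, then N-bromosuccinimide, should give the α'-bromo enone F6. Visible-light photoredox catalysis (Ru(bpy)3Cl2, blue light, 2,6-lutidine) with furan as co-solvent would generate the C1 α-keto radical, which adds to C2 of furan; oxidation and loss of a proton rearomatise to give 26.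

3. Step 3. Possible failure processes: insufficient enantiofacial or diastereofacial control in forming the quaternary centre, or interference of the bromoborane with the terminal alkyne. Fallback (sets out from 5 and returns at 7): LDA (2.2 equiv) and TMSCl in THF/HMPA at −78 °C → rt should give the bis-silylated (Z)-ketene acetal F7, which rearranges through the same chair to the racemic C-silyl alkyne acid F8. K2CO3/MeOH removes the alkynyl silyl group to give racemic 7; crystallisation of the 1-phenylethylammonium salt F9 (amine of the handedness that delivers the (2R,3S)-acid) and acidification would return enantiopure 7.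

**Further compounds**
F1 | step 8 | 4-[2-(tert-butyldimethylsilyloxy)ethyl]-2-[(methoxymethoxy)methyl]-4-methyl-3-(pent-4-yn-1-yl)hex-1-en-5-one | COCOCC(=C)[C@H](CCCC#C)[C@](C)(C(C)=O)CCO[Si](C)(C)C(C)(C)C
F2 | step 8 | methyl enol ether from F1 (C7=C8, E/Z mixture) | COCOCC(=C)[C@H](CCCC#C)[C@](C)(C(C)=COC)CCO[Si](C)(C)C(C)(C)C
F3 | step 8 | C7 aldehyde (C8 epimers) | COCOCC(=C)[C@H](CCCC#C)[C@](C)(C(C)C=O)CCO[Si](C)(C)C(C)(C)C
F4 | step 8 | C7 carboxylic acid (C8 epimers) | COCOCC(=C)[C@H](CCCC#C)[C@](C)(C(C)C(=O)O)CCO[Si](C)(C)C(C)(C)C
F5 | step 8 | Se-phenyl selenoester of F4 | COCOCC(=C)[C@H](CCCC#C)[C@](C)(C(C)C(=O)[Se]c1ccccc1)CCO[Si](C)(C)C(C)(C)C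
F6 | step 16 | 1-bromo-2-oxo-3-en-18,19-olide C12 acid (C1 epimers) | CC(=O)O[C@@H]1C[C@@]23COC(=O)C2=CC(=O)C(Br)[C@@H]3[C@@](C)(CC(=O)O)[C@@H]1C
F7 | step 3 | bis-silylated (Z)-silyl ketene acetal of 5 | C[Si](C)(C)C#CCCC/C=C(\O[Si](C)(C)C)OC/C=C(\C)CCO[Si](C)(C)C(C)(C)C
F8 | step 3 | racemic 3-[2-(tert-butyldimethylsilyloxy)ethyl]-3-methyl-2-[5-(trimethylsilyl)pent-4-yn-1-yl]pent-4-enoic acid (relative configuration of 7) | OC(=O)[C@H](CCCC#C[Si](C)(C)C)[C@](C)(C=C)CCO[Si](C)(C)C(C)(C)C
F9 | step 3 | 1-phenylethylammonium salt of 7 (one amine enantiomer, drawn without its configuration) | [O-]C(=O)[C@H](CCCC#C)[C@](C)(C=C)CCO[Si](C)(C)C(C)(C)C.CC([NH3+])c1ccccc1
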